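**Strategy**

The tetrahydrofuran ring (O1, C2 with the trimethoxyphenyl group, C3 with CH2OH, C4 with the benzyl group, C5) is disconnected at O1–C2. Because C2 carries both O1 and the electron-rich 3,4,5-trimethoxyphenyl ring, this bond can be made by trapping a benzylic cation; the cation is generated from a cyclopropane built of C2, C3 and C4, in which a formyl group on C4 provides C5 and O1. One Lewis-acid-catalysed Cloke–Wilson ring expansion of cyclopropanecarbaldehyde 15 thus breaks C2–C4, makes O1–C2, closes the five-membered ring and places the aryl group trans to the C3 arm. Enantioselective intramolecular cyclopropanation fixes C3 beforehand; face-selective hydrogenation of the enol ether sets C4 afterwards.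

Key step: step 12

Assumption: Rh2(S-PTTL)4 is taken to give the (1R,5S,6R) lactone 12 in step 8; should the sense of induction be the opposite, Rh2(R-PTTL)4 is used and nothing else changes. Atom labels O1 and C2–C5 are those of the target ring throughout.

**Route**

Step 1
Reactants: 1 3-hydroxy-4,5-dimethoxybenzaldehyde
Product: 2 3-(benzyloxy)-4,5-dimethoxybenzaldehyde
Conditions: BnBr, K2CO3, DMF, rt
Reagents that add atoms: benzyl bromide, BrCc1ccccc1
Why: Williamson ether synthesis; the phenoxide formed with K2CO3 displaces bromide, which masks the only O–H that would otherwise intercept the carbene of step 8.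

Step 2
Reactants: 2 3-(benzyloxy)-4,5-dimethoxybenzaldehyde
Product: 3 [3-(benzyloxy)-4,5-dimethoxyphenyl]methanol
Conditions: NaBH4, MeOH, 0 °C
Reagents that add atoms: none
Why: Borohydride 1,2-reduction of an aryl aldehyde to the benzylic alcohol; the aryl ethers are inert.

Step 3
Reactants: 3 [3-(benzyloxy)-4,5-dimethoxyphenyl]methanol
Product: 4 1-(benzyloxy)-5-(bromomethyl)-2,3-dimethoxybenzene
Conditions: PBr3, CH2Cl2, 0 °C
Reagents that add atoms: phosphorus tribromide, BrP(Br)Br
Why: Bromination of an electron-rich benzylic alcohol through its phosphite ester; the reactive bromide is used crude.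

Step 4
Reactants: 5 methyl (E)-3-(3,4,5-trimethoxyphenyl)prop-2-enoate
Product: 6 (E)-3-(3,4,5-trimethoxyphenyl)prop-2-en-1-ol
Conditions: iBu2AlH, CH2Cl2, −78 → 0 °C
Reagents that add atoms: none
Why: Twofold hydride transfer reduces the conjugated ester by 1,2-addition only, so the E-alkene needed for the cyclopropanation is kept.

Step 5
Reactants: 6 (E)-3-(3,4,5-trimethoxyphenyl)prop-2-en-1-ol; 7 2,2,6-trimethyl-4H-1,3-dioxin-4-one
Product: 9 (E)-3-(3,4,5-trimethoxyphenyl)prop-2-en-1-yl 3-oxobutanoate, via acetylketene 8 (not isolated)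
Conditions: toluene, 110 °C, acetone distilled off
Reagents that add atoms: none
Why: Thermal retro-hetero-Diels–Alder loss of acetone from 7 gives acetylketene, which acylates the allylic alcohol (acetoacetylation) under neutral conditions.

Step 6
Reactants: 9 (E)-3-(3,4,5-trimethoxyphenyl)prop-2-en-1-yl 3-oxobutanoate; 4 1-(benzyloxy)-5-(bromomethyl)-2,3-dimethoxybenzene
Product: 10 (E)-3-(3,4,5-trimethoxyphenyl)prop-2-en-1-yl 2-[3-(benzyloxy)-4,5-dimethoxybenzyl]-3-oxobutanoate (racemic at C2 of the butanoate)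
Conditions: K2CO3, acetone, 56 °C
Reagents that add atoms: none
Why: Acetoacetic ester C-alkylation with a reactive benzylic bromide; a slight excess of 9 limits double alkylation, and the new stereocentre is erased in step 7.

Step 7
Reactants: 10 (E)-3-(3,4,5-trimethoxyphenyl)prop-2-en-1-yl 2-[3-(benzyloxy)-4,5-dimethoxybenzyl]-3-oxobutanoate
Product: 11 (E)-3-(3,4,5-trimethoxyphenyl)prop-2-en-1-yl 3-[3-(benzyloxy)-4,5-dimethoxyphenyl]-2-diazopropanoate
Conditions: p-ABSA, DBU, MeCN, 0 °C → rt
Reagents that add atoms: 4-acetamidobenzenesulfonyl azide, CC(=O)Nc1ccc(cc1)S(=O)(=O)N=[N+]=[N-]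
Why: Deacylative Regitz diazo transfer; the enolate adds to the sulfonyl azide and the adduct fragments with passage of the acetyl group to the sulfonamide nitrogen, which is the dependable way to place a diazo group on an ester carbon that a single carbonyl group could not activate for diazo transfer.

Step 8
Reactants: 11 (E)-3-(3,4,5-trimethoxyphenyl)prop-2-en-1-yl 3-[3-(benzyloxy)-4,5-dimethoxyphenyl]-2-diazopropanoate
Product: 12 (1R,5S,6R)-1-[3-(benzyloxy)-4,5-dimethoxybenzyl]-6-(3,4,5-trimethoxyphenyl)-3-oxabicyclo[3.1.0]hexan-2-one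
Conditions: Rh2(S-PTTL)4 (1 mol %), CH2Cl2, −78 °C, slow addition of 11
Reagents that add atoms: none
Why: Enantioselective intramolecular cyclopropanation by a rhodium carbene; the ester tether enforces cis fusion, the E-alkene geometry puts the aryl group trans to the lactone CH2, the chiral carboxylate ligands choose the alkene face and so fix C3 (C5 of the lactone), and a bulky carboxylate at low temperature is the combination known to hold back 1,2-hydride shift in α-alkyl carbenes.

Step 9
Reactants: 12 (1R,5S,6R)-1-[3-(benzyloxy)-4,5-dimethoxybenzyl]-6-(3,4,5-trimethoxyphenyl)-3-oxabicyclo[3.1.0]hexan-2-one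
Product: 13 (1R,2R,3S)-1-[3-(benzyloxy)-4,5-dimethoxybenzyl]-3-(hydroxymethyl)-N-methoxy-N-methyl-2-(3,4,5-trimethoxyphenyl)cyclopropane-1-carboxamide
Conditions: MeNH(OMe)·HCl, AlMe3, CH2Cl2, 0 °C → rt
Reagents that add atoms: N,O-dimethylhydroxylamine hydrochloride, CNOC.Cl
Why: Weinreb aminolysis of a strained lactone by the aluminium amide formed in the flask; no stereocentre is touched, and the crude hydroxy amide is carried on at once so that it cannot close back to the lactone.

Step 10
Reactants: 13 (1R,2R,3S)-1-[3-(benzyloxy)-4,5-dimethoxybenzyl]-3-(hydroxymethyl)-N-methoxy-N-methyl-2-(3,4,5-trimethoxyphenyl)cyclopropane-1-carboxamide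
Product: 14 (1R,2R,3S)-1-[3-(benzyloxy)-4,5-dimethoxybenzyl]-3-{[(tert-butyldimethylsilyl)oxy]methyl}-N-methoxy-N-methyl-2-(3,4,5-trimethoxyphenyl)cyclopropane-1-carboxamide
Conditions: TBSCl, imidazole, DMF, 0 °C → rt
Reagents that add atoms: tert-butyldimethylsilyl chloride, CC(C)(C)[Si](C)(C)Cl
Why: Imidazole-promoted silylation of the primary alcohol; it rules out relactonisation and supplies the bulky group that later shields one face of C4.

Step 11
Reactants: 14 (1R,2R,3S)-1-[3-(benzyloxy)-4,5-dimethoxybenzyl]-3-{[(tert-butyldimethylsilyl)oxy]methyl}-N-methoxy-N-methyl-2-(3,4,5-trimethoxyphenyl)cyclopropane-1-carboxamide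
Product: 15 (1R,2R,3S)-1-[3-(benzyloxy)-4,5-dimethoxybenzyl]-3-{[(tert-butyldimethylsilyl)oxy]methyl}-2-(3,4,5-trimethoxyphenyl)cyclopropane-1-carbaldehyde
Conditions: iBu2AlH, THF, −78 °C
Reagents that add atoms: none
Why: Reduction of a Weinreb amide stops at the aldehyde because the chelated tetrahedral aluminium adduct survives until work-up; silyl and benzyl ethers are inert at this temperature.

Step 12
Reactants: 15 (1R,2R,3S)-1-[3-(benzyloxy)-4,5-dimethoxybenzyl]-3-{[(tert-butyldimethylsilyl)oxy]methyl}-2-(3,4,5-trimethoxyphenyl)cyclopropane-1-carbaldehyde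
Product: 16 tert-butyl{[(2R,3S)-4-[3-(benzyloxy)-4,5-dimethoxybenzyl]-2-(3,4,5-trimethoxyphenyl)-2,3-dihydrofuran-3-yl]methoxy}dimethylsilane
Conditions: Sc(OTf)3 (10 mol %), 4 Å molecular sieves, CH2Cl2, −20 → 0 °C; Et3N quench
Reagents that add atoms: none
Why: Sc(OTf)3 binds the formyl oxygen and the cyclopropane bond C2–C4, flanked by the aryl donor and the activated acceptor, heterolyses to a contact ion pair of a benzylic cation at C2 and a scandium enolate C4=C5–O, whose oxygen then bonds to C2. This is a Lewis-acid-catalysed Cloke–Wilson rearrangement of a donor–acceptor cyclopropyl aldehyde. The one ring closes by O-alkylation of the enolate, a 5-(enolendo)-exo-trig closure onto the planar cation that is feasible for oxygen because its in-plane lone pair reaches C2. The new stereocentre C2 is controlled by the existing centre C3: the aryl group takes the face away from the silyloxymethyl arm, and since closure is reversible under the Lewis acid this trans ether is also the thermodynamic outcome, while no bond to C3 is broken, so the configuration set in step 8 is kept. The step needs cleavage of C2–C4 and not C3–C4, and O-closure and not Friedel–Crafts capture of the cation by the pendant benzyl ring; the first is secured by the aryl donor being on C2 only, the second by the enolate oxygen being held next to C2 in the ion pair, supported by a catalytic Lewis acid, low temperature and an amine quench as soon as 15 is consumed.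

Step 13
Reactants: 16 tert-butyl{[(2R,3S)-4-[3-(benzyloxy)-4,5-dimethoxybenzyl]-2-(3,4,5-trimethoxyphenyl)-2,3-dihydrofuran-3-yl]methoxy}dimethylsilane
Product: 18 tert-butyl{[(2R,3S,4S)-4-(3-hydroxy-4,5-dimethoxybenzyl)-2-(3,4,5-trimethoxyphenyl)tetrahydrofuran-3-yl]methoxy}dimethylsilane, via saturated benzyl ether 17 (not isolated)
Conditions: H2 (1 atm), 10% Pd/C, EtOAc, rt
Reagents that add atoms: none
Why: Heterogeneous syn-hydrogenation in which the enol ether C4=C5 binds the catalyst on the face opposite the bulky CH2OTBS group on the adjacent C3, so hydrogen arrives anti to that arm and the benzyl group at C4 ends cis to it (4S); the same catalyst then hydrogenolyses the aryl benzyl ether, and neutral EtOAc at 1 atm with stopping at full conversion should spare the C2–O1 benzylic ether.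

Step 14
Reactants: 18 tert-butyl{[(2R,3S,4S)-4-(3-hydroxy-4,5-dimethoxybenzyl)-2-(3,4,5-trimethoxyphenyl)tetrahydrofuran-3-yl]methoxy}dimethylsilane
Product: 19 [(2R,3S,4S)-4-(3-hydroxy-4,5-dimethoxybenzyl)-2-(3,4,5-trimethoxyphenyl)tetrahydrofuran-3-yl]methanol
Conditions: Bu4NF, THF, 0 °C → rt
Reagents that add atoms: none
Why: Fluoride-induced desilylation of the primary silyl ether under non-acidic conditions, which leaves the acid-sensitive C2–O1 benzylic ether and all three stereocentres untouched.

**Compound list**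

1 | 3-hydroxy-4,5-dimethoxybenzaldehyde | COc1cc(C=O)cc(O)c1OC | starting material
2 | 3-(benzyloxy)-4,5-dimethoxybenzaldehyde | COc1cc(C=O)cc(OCc2ccccc2)c1OC | intermediate
3 | [3-(benzyloxy)-4,5-dimethoxyphenyl]methanol | COc1cc(CO)cc(OCc2ccccc2)c1OC | intermediate
4 | 1-(benzyloxy)-5-(bromomethyl)-2,3-dimethoxybenzene | COc1cc(CBr)cc(OCc2ccccc2)c1OC | intermediate
5 | methyl (E)-3-(3,4,5-trimethoxyphenyl)prop-2-enoate | COc1cc(/C=C/C(=O)OC)cc(OC)c1OC | starting material
6 | (E)-3-(3,4,5-trimethoxyphenyl)prop-2-en-1-ol | COc1cc(/C=C/CO)cc(OC)c1OC | intermediate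
7 | 2,2,6-trimethyl-4H-1,3-dioxin-4-one | CC1=CC(=O)OC(C)(C)O1 | starting material
8 | acetylketene (but-1-ene-1,3-dione) | CC(=O)C=C=O | intermediate
9 | (E)-3-(3,4,5-trimethoxyphenyl)prop-2-en-1-yl 3-oxobutanoate | COc1cc(/C=C/COC(=O)CC(C)=O)cc(OC)c1OC | intermediate
10 | (E)-3-(3,4,5-trimethoxyphenyl)prop-2-en-1-yl 2-[3-(benzyloxy)-4,5-dimethoxybenzyl]-3-oxobutanoate (racemic) | COc1cc(/C=C/COC(=O)C(Cc2cc(OC)c(OC)c(OCc3ccccc3)c2)C(C)=O)cc(OC)c1OC | intermediate
11 | (E)-3-(3,4,5-trimethoxyphenyl)prop-2-en-1-yl 3-[3-(benzyloxy)-4,5-dimethoxyphenyl]-2-diazopropanoate | COc1cc(/C=C/COC(=O)C(=[N+]=[N-])Cc2cc(OC)c(OC)c(OCc3ccccc3)c2)cc(OC)c1OC | intermediate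
12 | (1R,5S,6R)-1-[3-(benzyloxy)-4,5-dimethoxybenzyl]-6-(3,4,5-trimethoxyphenyl)-3-oxabicyclo[3.1.0]hexan-2-one | O=C1[C@]2(Cc3cc(OC)c(OC)c(OCc4ccccc4)c3)[C@@H](c3cc(OC)c(OC)c(OC)c3)[C@@H]2CO1 | intermediate
13 | (1R,2R,3S)-1-[3-(benzyloxy)-4,5-dimethoxybenzyl]-3-(hydroxymethyl)-N-methoxy-N-methyl-2-(3,4,5-trimethoxyphenyl)cyclopropane-1-carboxamide | CON(C)C(=O)[C@]1(Cc2cc(OC)c(OC)c(OCc3ccccc3)c2)[C@@H](c2cc(OC)c(OC)c(OC)c2)[C@@H]1CO | intermediate
14 | (1R,2R,3S)-1-[3-(benzyloxy)-4,5-dimethoxybenzyl]-3-{[(tert-butyldimethylsilyl)oxy]methyl}-N-methoxy-N-methyl-2-(3,4,5-trimethoxyphenyl)cyclopropane-1-carboxamide | CON(C)C(=O)[C@]1(Cc2cc(OC)c(OC)c(OCc3ccccc3)c2)[C@@H](c2cc(OC)c(OC)c(OC)c2)[C@@H]1CO[Si](C)(C)C(C)(C)C | intermediate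
15 | (1R,2R,3S)-1-[3-(benzyloxy)-4,5-dimethoxybenzyl]-3-{[(tert-butyldimethylsilyl)oxy]methyl}-2-(3,4,5-trimethoxyphenyl)cyclopropane-1-carbaldehyde | O=C[C@]1(Cc2cc(OC)c(OC)c(OCc3ccccc3)c2)[C@@H](c2cc(OC)c(OC)c(OC)c2)[C@@H]1CO[Si](C)(C)C(C)(C)C | intermediate
16 | tert-butyl{[(2R,3S)-4-[3-(benzyloxy)-4,5-dimethoxybenzyl]-2-(3,4,5-trimethoxyphenyl)-2,3-dihydrofuran-3-yl]methoxy}dimethylsilane | COc1cc(CC2=CO[C@@H](c3cc(OC)c(OC)c(OC)c3)[C@@H]2CO[Si](C)(C)C(C)(C)C)cc(OCc4ccccc4)c1OC | intermediate
17 | tert-butyl{[(2R,3S,4S)-4-[3-(benzyloxy)-4,5-dimethoxybenzyl]-2-(3,4,5-trimethoxyphenyl)tetrahydrofuran-3-yl]methoxy}dimethylsilane | COc1cc(C[C@@H]2CO[C@@H](c3cc(OC)c(OC)c(OC)c3)[C@@H]2CO[Si](C)(C)C(C)(C)C)cc(OCc4ccccc4)c1OC | intermediate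
18 | tert-butyl{[(2R,3S,4S)-4-(3-hydroxy-4,5-dimethoxybenzyl)-2-(3,4,5-trimethoxyphenyl)tetrahydrofuran-3-yl]methoxy}dimethylsilane | COc1cc(C[C@@H]2CO[C@@H](c3cc(OC)c(OC)c(OC)c3)[C@@H]2CO[Si](C)(C)C(C)(C)C)cc(O)c1OC | intermediate
19 | [(2R,3S,4S)-4-(3-hydroxy-4,5-dimethoxybenzyl)-2-(3,4,5-trimethoxyphenyl)tetrahydrofuran-3-yl]methanol | COc1cc(C[C@@H]2CO[C@@H](c3cc(OC)c(OC)c(OC)c3)[C@@H]2CO)cc(O)c1OC | target

**Step count and risks**

Total step count: 14. Longest linear sequence: 12 steps (steps 1, 2, 3, 6, 7, 8, 9, 10, 11, 12, 13, 14).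

The three steps most likely to fail:

Step 8. What may go wrong: the benzylic β-hydrogens of the rhodium carbene may shift (1,2-hydride migration) faster than the tethered alkene is reached, and facial discrimination may be incomplete. The fallback takes the β-hydrogens out of the carbene and installs the benzyl group afterwards; it sets out from alcohol 6 and comes back at 12. Acylation of 6 with bromoacetyl bromide and NaHCO3 in MeCN gives (E)-3-(3,4,5-trimethoxyphenyl)prop-2-en-1-yl 2-bromoacetate F1. N,N'-ditosylhydrazine and DBU convert it into (E)-3-(3,4,5-trimethoxyphenyl)prop-2-en-1-yl 2-diazoacetate F2. Intramolecular cyclopropanation with a chiral dirhodium carboxamidate, Rh2(4S-MPPIM)4 or its enantiomer (a catalyst class developed for E-allylic diazoacetates), gives (1R,5S,6S)-6-(3,4,5-trimethoxyphenyl)-3-oxabicyclo[3.1.0]hexan-2-one F3. Deprotonation of its only α-hydrogen, at the ring-fusion carbon, with LiN(iPr)2 in THF at −78 °C and alkylation of the cyclopropyl ester enolate with bromide 4 gives 12; the cis ring fusion permits only retention.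

Step 12. What may go wrong: the ionised intermediate may be diverted from O-closure by Friedel–Crafts attack of the C2 cation on the electron-rich benzyl ring, and the enol ether formed may ionise again and break down while the Lewis acid is present. The fallback moves the ring expansion to the amide oxidation level, where the closed product is a cation that cannot re-ionise; it sets out from 14 and comes back at 16. Treatment of 14 with TfOH (1 equiv) in CH2Cl2 at −40 °C lets the amide oxygen close on C2 to an iminium ether. Buffered aqueous hydrolysis of this gives (4S,5R)-3-[3-(benzyloxy)-4,5-dimethoxybenzyl]-4-{[(tert-butyldimethylsilyl)oxy]methyl}-5-(3,4,5-trimethoxyphenyl)dihydrofuran-2(3H)-one F4, whose epimers at C3 are of no consequence. Reduction with iBu2AlH in toluene at −78 °C gives the lactol (4S,5R)-3-[3-(benzyloxy)-4,5-dimethoxybenzyl]-4-{[(tert-butyldimethylsilyl)oxy]methyl}-5-(3,4,5-trimethoxyphenyl)tetrahydrofuran-2-ol F5. Dehydration of F5 with MsCl and Et3N under basic conditions gives enol ether 16.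

Step 13. What may go wrong: hydrogen may be delivered to C4 with poor facial discrimination, and the catalyst may go on to hydrogenolyse the ring C2–O1 benzylic bond while the benzyl ether is being cleaved. The fallback replaces substrate control by catalyst control and separates the two tasks; it sets out from 16 and comes back at 18 by way of 17, which is isolated in this variant, so no new compound arises (F0). Homogeneous hydrogenation of 16 with a cationic iridium N,P-ligand catalyst of the type [Ir(cod)(tBu-PHOX)][B(3,5-(CF3)2C6H3)4] is screened with both ligand enantiomers for the matched case giving the 4S isomer; such catalysts reduce cyclic enol ethers and leave benzyl ethers alone, so 17 is obtained. Transfer hydrogenolysis of 17 (10% Pd/C, cyclohexa-1,4-diene, EtOH), which is slow for alkyl benzylic ethers such as C2–O1, then gives 18.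

**Further compounds**

F1 | step 8 | (E)-3-(3,4,5-trimethoxyphenyl)prop-2-en-1-yl 2-bromoacetate | COc1cc(/C=C/COC(=O)CBr)cc(OC)c1OC
F2 | step 8 | (E)-3-(3,4,5-trimethoxyphenyl)prop-2-en-1-yl 2-diazoacetate | COc1cc(/C=C/COC(=O)C=[N+]=[N-])cc(OC)c1OC
F3 | step 8 | (1R,5S,6S)-6-(3,4,5-trimethoxyphenyl)-3-oxabicyclo[3.1.0]hexan-2-one | O=C1[C@@H]2[C@@H](c3cc(OC)c(OC)c(OC)c3)[C@@H]2CO1
F4 | step 12 | (4S,5R)-3-[3-(benzyloxy)-4,5-dimethoxybenzyl]-4-{[(tert-butyldimethylsilyl)oxy]methyl}-5-(3,4,5-trimethoxyphenyl)dihydrofuran-2(3H)-one | COc1cc(CC2C(=O)O[C@@H](c3cc(OC)c(OC)c(OC)c3)[C@@H]2CO[Si](C)(C)C(C)(C)C)cc(OCc4ccccc4)c1OC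
F5 | step 12 | (4S,5R)-3-[3-(benzyloxy)-4,5-dimethoxybenzyl]-4-{[(tert-butyldimethylsilyl)oxy]methyl}-5-(3,4,5-trimethoxyphenyl)tetrahydrofuran-2-ol | COc1cc(CC2C(O)O[C@@H](c3cc(OC)c(OC)c(OC)c3)[C@@H]2CO[Si](C)(C)C(C)(C)C)cc(OCc4ccccc4)c1OC
F0 | step 13 | none | none
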